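The constants give the first step of the scheme a forward rate and a back rate, and their ratio, being free of time, shows where each electrophile curve can go.

    electrophile + nucleophile ⇌ acid set free + target (K1 = 0.376, k1 = 1.04 /M/h)
    nucleophile + acid set free ⇌ protonated nucleophile, settled at all times (K2 = 1200 /M)
    acid set free + free base ⇌ salt of the base, settled at all times (K3 = 13000 /M)
    free base + target → over-reaction product (k4 = 0.147 /M/h)
    crystals ⇌ acid set free, rate k5*(cs5 - [acid set free]) while solid is left; crystals form when [acid set free] > cs5 (cs5 = 0.52 mM, k5 = 1.43 /h)

all flasks: electrophile 0.050 M; protonated nucleophile 0.950 equiv; time 10 d

| charge | free base |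
|---|---|
| blue | 1.50 equiv |
| violet | 3.00 equiv |
| ochre | 6.00 equiv |

- part of the electrophile that has reacted at the end, blue
- part of the electrophile that has reacted at the end, violet
- part of the electrophile that has reacted at the end, ochre
- what raising the equivalents of free base from its lowest to its highest value here does to the part of the electrophile that has reacted (changes below 5 percentage points count as none) (no change / it rises / it falls)

- acid set free is meant together with its crystals
- solid, in amounts per volume of the solution: crystals
- run time (blue): 10 d

1. Slope. In blue, as charged, nucleophile has a forward half-life of 0.56 d, shorter than the 2.6 d of target under over-reaction. So electrophile falls steeply at first.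

2. The ratio. Back rate over forward rate of the first step is R = ([acid set free]/cs5) × ([target]/[electrophile]) × (cA/[nucleophile])/G, where the balance number G, K1 times cA over cs5, is 36.2. The curve flattens where R reaches 1.

3. The knee. In blue, let x be the part of electrophile reacted and e = 0.950 the protonated nucleophile per electrophile. When [acid set free] reaches cs5, crystals begin. At that point, the balances of steps 2 and 3 give 12.9% of the base free and 38.4% of the remaining nucleophile protonated. The acid budget puts this at x = 52.1%, near 0.946 d on a plain second-order curve.

4. The level. With acid at cs5 in blue, R = 1 reads x = H(1 − x)(e − x), with H = G(1 − g) = 22.3. This gives x = 78.6%. Target's half-life at that free base is 20.3 d, longer than the 10 d run, so you leave that drain out of this estimate, though it is not nil, and commit to this level for blue.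

5. The other curve. Ochre's 6.00 equiv of free base exceeds the acid that e and its full reaction can bring. Taking R as small there, nucleophile is the limiting reagent, and the second-order curve reaches 89.8% at 10 d. This reckoning puts no number on violet. The rise from blue to ochre is 11 percentage points, more than 5 points.

The forecast says 80%, 88% and 90%, so it rises, on the ground that in blue “the acid reaches its solubility limit and crystallises”. Its blue figure stands above this reckoning's 78.6%.

The flask gives 77.8% in blue, 87.2% in violet and 89.5% in ochre: it rises, by 12 points. At 10.0 d, blue holds crystals at 0.0240 M and ochre at 0 M. With the other amounts and the time held, violet's answer has moved by 5 points at 0.864 equiv or 1.09 equiv of protonated nucleophile. From the end readings, R in blue is 0.779. In the flask like blue but with 6.00 equiv of free base, which reaches 89.5%, R is 0.00843.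

The numbers of this flask are assumed.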